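Everything rests on one disconnection around the dihydrofuran ring: the O1–C2 bond, the bond joining the vinyl α-carbon to the formyl carbon, and a temporary ester bond from that carbon to the oxygen on C3. The feature exploited is the cis relationship between the 1-formylvinyl group on C2 and the acyloxy oxygen on C3, which lets the formyl carbon and that oxygen be locked in a cis-fused five-membered α-methylene lactone. One palladium-catalysed carbonylative cascade closes the dihydrofuran ring and the lactone ring and sets C2 from C3. Its precursor is an open-chain ortho-hydroxyphenyl buta-2,3-dienyl carbinol, (S) at the future C3, with phenol and carbinol hydroxyl free and the side-chain alcohol silylated.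

Key step: step 9

Atom numbers are those of the 2,3-dihydro-1-benzofuran of the target. TBS = tert-butyldimethylsilyl, TIPS = triisopropylsilyl, TES = triethylsilyl, THP = tetrahydro-2H-pyran-2-yl.

Assumption: (S)-BINOL in step 6 is taken to send the alkynyl group to the Si face of aldehyde 8, the sense expected for simple aryl aldehydes; if this aldehyde answers in the opposite sense, (R)-BINOL is used and nothing else changes.

Step 1
Reactants: 1 4-acetylphenyl acetate
Product: 2 4-[(1S)-1-hydroxyethyl]phenyl acetate
Conditions: RuCl[(S,S)-TsDPEN](p-cymene) (1 mol %), HCO2H/Et3N (5:2), 30 °C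
Reagents that add atoms: none
Why: Noyori asymmetric transfer hydrogenation of an aryl methyl ketone, in which the ruthenium hydride of the (S,S)-diamine catalyst delivers hydride to the Re face of the carbonyl and so sets the (S)-carbinol, while the aryl acetate is inert to the formic acid–triethylamine medium.

Step 2
Reactants: 2 4-[(1S)-1-hydroxyethyl]phenyl acetate
Product: 3 4-[(1S)-1-(tert-butyldimethylsilyloxy)ethyl]phenyl acetate
Conditions: TBSOTf, 2,6-lutidine, CH2Cl2, −78 to 0 °C
Reagents that add atoms: tert-butyldimethylsilyl trifluoromethanesulfonate, CC(C)(C)[Si](C)(C)OS(=O)(=O)C(F)(F)F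
Why: O-silylation of a secondary alcohol with a silyl triflate and a non-nucleophilic pyridine base, chosen because a nucleophilic amine would attack the aryl acetate; the stereocentre is not touched.

Step 3
Reactants: 3 4-[(1S)-1-(tert-butyldimethylsilyloxy)ethyl]phenyl acetate
Product: 4 4-[(1S)-1-(tert-butyldimethylsilyloxy)ethyl]phenol
Conditions: K2CO3 (0.2 equiv), MeOH, 0 °C to rt
Reagents that add atoms: none
Why: Base-catalysed transesterification, in which methoxide cleaves the aryl ester (phenoxide leaving group) far faster than it could attack the alkyl silyl ether.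

Step 4
Reactants: 4 4-[(1S)-1-(tert-butyldimethylsilyloxy)ethyl]phenol, 5 formaldehyde (as paraformaldehyde)
Product: 7 5-[(1S)-1-(tert-butyldimethylsilyloxy)ethyl]-2-hydroxybenzaldehyde, via hydroxymethylphenol 6 (not isolated)
Conditions: MgCl2, Et3N, (CH2O)n, THF, reflux
Reagents that add atoms: none
Why: Casiraghi–Skattebøl ortho-formylation, in which the magnesium phenoxide directs hydroxymethylation to an ortho position (the two are equivalent) and a second formaldehyde oxidises the chelated benzylic alkoxide by Oppenauer-type hydride transfer, a redox that the silylated side-chain carbinol cannot enter.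

Step 5
Reactants: 7 5-[(1S)-1-(tert-butyldimethylsilyloxy)ethyl]-2-hydroxybenzaldehyde
Product: 8 5-[(1S)-1-(tert-butyldimethylsilyloxy)ethyl]-2-(triisopropylsilyloxy)benzaldehyde
Conditions: TIPSCl, imidazole, DMF, rt
Reagents that add atoms: chlorotriisopropylsilane, CC(C)[Si](Cl)(C(C)C)C(C)C
Why: Imidazole-promoted silylation of the phenol, with the bulky triisopropylsilyl group chosen because it should resist migration to the neighbouring alkoxide formed in steps 6 and 7 and is still removed selectively by fluoride in step 8.

Step 6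
Reactants: 8 5-[(1S)-1-(tert-butyldimethylsilyloxy)ethyl]-2-(triisopropylsilyloxy)benzaldehyde, 9 2-(prop-2-yn-1-yloxy)tetrahydro-2H-pyran
Product: 11 (1S)-1-{5-[(1S)-1-(tert-butyldimethylsilyloxy)ethyl]-2-(triisopropylsilyloxy)phenyl}-4-(tetrahydro-2H-pyran-2-yloxy)but-2-yn-1-ol (both epimers at the acetal carbon), via ethylzinc acetylide 10 (not isolated)
Conditions: 9 (2 equiv), Et2Zn (2 equiv), Cy2NH (5 mol %), Et2O, rt; then (S)-BINOL (20 mol %), Ti(OiPr)4 (50 mol %), 8, rt
Reagents that add atoms: none
Why: Catalytic enantioselective alkynylzinc addition to an aryl aldehyde under BINOL–titanium control, in which the acetylide adds to the Si face of the activated aldehyde and so sets the (S)-carbinol that becomes C3, the distant side-chain centre having no influence.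

Step 7
Reactants: 11 propargylic alcohol with the THP-oxymethyl alkyne terminus
Product: 12 (1S)-1-{5-[(1S)-1-(tert-butyldimethylsilyloxy)ethyl]-2-(triisopropylsilyloxy)phenyl}buta-2,3-dien-1-ol
Conditions: LiAlH4, Et2O, 0 °C to reflux
Reagents that add atoms: none
Why: SN2′-type hydride reduction of a 4-alkoxybut-2-yn-1-ol to an α-allenol, in which the alkoxyaluminium hydride delivers hydride to the alkyne carbon next to the carbinol (trans-hydroalumination) and the vinylalanate expels the tetrahydropyranyloxy group by 1,2-elimination, leaving the carbinol centre untouched.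

Step 8
Reactants: 12 allenyl carbinol with the phenol as TIPS ether
Product: 13 (1S)-1-{5-[(1S)-1-(tert-butyldimethylsilyloxy)ethyl]-2-hydroxyphenyl}buta-2,3-dien-1-ol
Conditions: Bu4NF (1.1 equiv), AcOH (1.1 equiv), THF, 0 °C
Reagents that add atoms: none
Why: Fluoride-mediated desilylation that is selective for the aryl silyl ether because phenoxide is by far the better leaving group, with acetic acid buffering to spare the allenyl carbinol and the secondary alkyl silyl ether.

Step 9
Reactants: 13 (1S)-1-{5-[(1S)-1-(tert-butyldimethylsilyloxy)ethyl]-2-hydroxyphenyl}buta-2,3-dien-1-ol, 14 carbon monoxide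
Product: 15 (3aR,8bR)-7-[(1S)-1-(tert-butyldimethylsilyloxy)ethyl]-3-methylidene-3a,8b-dihydrofuro[3,2-b][1]benzofuran-2(3H)-one
Conditions: PdCl2(MeCN)2 (10 mol %), p-benzoquinone (1.5 equiv), NaOAc (1 equiv), CO (1 atm), THF, 0 °C to rt
Reagents that add atoms: none
Why: Divalent palladium binds the allene, the phenol oxygen adds to the allene carbon next to the carbinol and leaves a σ-vinylpalladium on the central carbon, CO inserts, and the C3 hydroxyl takes the acyl group, releasing zerovalent palladium that p-benzoquinone reoxidises. The closest known reactions are the oxypalladation–alkoxycarbonylation of hydroxy allenes to 2-(tetrahydrofuran-2-yl)acrylates and the intramolecular alkoxycarbonylation of hydroxy alkenes to cis-fused bicyclic lactones; their merger on one substrate is where the route carries its risk. The dihydrofuran ring closes by 5-exo-trig attack of oxygen on the proximal allene carbon and the lactone ring by 5-exo-trig acyl substitution at the acylpalladium carbon. The new stereocentre C2 is controlled by C3: coordination of the C3 hydroxyl to palladium should favour the cis adduct, only the cis acylpalladium can reach that hydroxyl, and reversible oxypalladation should return the trans adduct to the allene. The step needs the phenol and not the carbinol hydroxyl to be the first nucleophile, because 5-endo attack of the carbinol oxygen on the allene terminus is a known mode of α-allenols and would lead to a 2,5-dihydrofuran or an isomeric six-membered lactone. The higher acidity of the phenol, the acetate buffer (which also keeps the released acid from ionising the ortho-hydroxybenzylic alcohol) and the favourable exo closure are what stand against that.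

Step 10
Reactants: 15 cis-fused α-methylene lactone
Product: 16 (2R,3R)-5-[(1S)-1-(tert-butyldimethylsilyloxy)ethyl]-2-(3-hydroxyprop-1-en-2-yl)-2,3-dihydro-1-benzofuran-3-ol
Conditions: iBu2AlH (4 equiv), CH2Cl2, −78 to 0 °C; aq. potassium sodium tartrate work-up
Reagents that add atoms: none
Why: Exhaustive 1,2-reduction of the unsaturated lactone by the aluminium hydride (ester to alcohols) opens it to the primary allylic alcohol and the C3 alcohol without touching the silyl ether, the alkene or any stereocentre.

Step 11
Reactants: 16 diol with primary allylic and C3 hydroxyl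
Product: 17 (2R,3R)-2-[3-(tert-butyldimethylsilyloxy)prop-1-en-2-yl]-5-[(1S)-1-(tert-butyldimethylsilyloxy)ethyl]-2,3-dihydro-1-benzofuran-3-ol
Conditions: TBSCl (1.1 equiv), imidazole, CH2Cl2, −20 to 0 °C
Reagents that add atoms: tert-butyldimethylsilyl chloride, CC(C)(C)[Si](C)(C)Cl
Why: Chemoselective silylation, since the unhindered primary allylic hydroxyl reacts with the silyl chloride far faster than the hindered secondary benzylic hydroxyl on C3.

Step 12
Reactants: 17 C3 alcohol with both other hydroxyls silylated
Product: 18 (2R,3R)-2-[3-(tert-butyldimethylsilyloxy)prop-1-en-2-yl]-5-[(1S)-1-(tert-butyldimethylsilyloxy)ethyl]-2,3-dihydro-1-benzofuran-3-yl 3-methylbutanoate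
Conditions: (Me2CHCH2CO)2O, Et3N, DMAP (cat.), CH2Cl2, 0 °C to rt
Reagents that add atoms: 3-methylbutanoic anhydride, CC(C)CC(=O)OC(=O)CC(C)C
Why: DMAP-catalysed acyl transfer (Steglich-type acylation) to the only free hydroxyl installs the isovalerate with retention at C3, the anhydride being chosen so that no strong acid is formed.

Step 13
Reactants: 18 bis-silyl ether isovalerate
Product: 19 (2R,3R)-5-[(1S)-1-hydroxyethyl]-2-(3-hydroxyprop-1-en-2-yl)-2,3-dihydro-1-benzofuran-3-yl 3-methylbutanoate
Conditions: HF·pyridine, pyridine, THF, 0 °C to rt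
Reagents that add atoms: none
Why: Fluoride-mediated cleavage of both silyl ethers under pyridine-buffered, nearly neutral conditions, so that the benzylic ester should neither ionise nor migrate and no alkoxide is formed that could trigger elimination to the benzofuran.

Step 14
Reactants: 19 diol with primary allylic and secondary benzylic hydroxyl
Product: 20 (2R,3R)-5-[(1S)-1-hydroxyethyl]-2-(3-oxoprop-1-en-2-yl)-2,3-dihydro-1-benzofuran-3-yl 3-methylbutanoate
Conditions: TEMPO (20 mol %), PhI(OAc)2 (1.1 equiv), CH2Cl2, 0 °C to rt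
Reagents that add atoms: none
Why: Oxoammonium-mediated alcohol oxidation (TEMPO with a hypervalent iodine co-oxidant) is strongly selective for primary over secondary alcohols, so the allylic primary alcohol should give the enal while the side-chain carbinol stays.

Step 15
Reactants: 20 hydroxy enal
Product: 21 (2R,3R)-5-[(1S)-1-acetoxyethyl]-2-(3-oxoprop-1-en-2-yl)-2,3-dihydro-1-benzofuran-3-yl 3-methylbutanoate (target)
Conditions: Ac2O, pyridine, DMAP (cat.), CH2Cl2, 0 °C
Reagents that add atoms: acetic anhydride, CC(=O)OC(C)=O
Why: Acetylation of the remaining secondary alcohol by nucleophilic acyl transfer proceeds with retention under mild conditions that the enal and the C3 ester should tolerate.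

Compound list
1 | 4-acetylphenyl acetate | CC(=O)Oc1ccc(C(C)=O)cc1 | starting material
2 | 4-[(1S)-1-hydroxyethyl]phenyl acetate | C[C@H](O)c1ccc(OC(C)=O)cc1 | intermediate
3 | 4-[(1S)-1-(tert-butyldimethylsilyloxy)ethyl]phenyl acetate | C[C@H](O[Si](C)(C)C(C)(C)C)c1ccc(OC(C)=O)cc1 | intermediate
4 | 4-[(1S)-1-(tert-butyldimethylsilyloxy)ethyl]phenol | C[C@H](O[Si](C)(C)C(C)(C)C)c1ccc(O)cc1 | intermediate
5 | formaldehyde (as paraformaldehyde) | C=O | starting material
6 | 4-[(1S)-1-(tert-butyldimethylsilyloxy)ethyl]-2-(hydroxymethyl)phenol (magnesium salt in the flask, not isolated) | C[C@H](O[Si](C)(C)C(C)(C)C)c1ccc(O)c(CO)c1 | intermediate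
7 | 5-[(1S)-1-(tert-butyldimethylsilyloxy)ethyl]-2-hydroxybenzaldehyde | C[C@H](O[Si](C)(C)C(C)(C)C)c1ccc(O)c(C=O)c1 | intermediate
8 | 5-[(1S)-1-(tert-butyldimethylsilyloxy)ethyl]-2-(triisopropylsilyloxy)benzaldehyde | C[C@H](O[Si](C)(C)C(C)(C)C)c1ccc(O[Si](C(C)C)(C(C)C)C(C)C)c(C=O)c1 | intermediate
9 | 2-(prop-2-yn-1-yloxy)tetrahydro-2H-pyran (racemic) | C#CCOC1CCCCO1 | starting material
10 | ethyl[3-(tetrahydro-2H-pyran-2-yloxy)prop-1-yn-1-yl]zinc (not isolated) | CC[Zn]C#CCOC1CCCCO1 | intermediate
11 | (1S)-1-{5-[(1S)-1-(tert-butyldimethylsilyloxy)ethyl]-2-(triisopropylsilyloxy)phenyl}-4-(tetrahydro-2H-pyran-2-yloxy)but-2-yn-1-ol (both epimers at the acetal carbon) | C1CCCC(O1)OCC#C[C@H](O)c1cc([C@H](C)O[Si](C)(C)C(C)(C)C)ccc1O[Si](C(C)C)(C(C)C)C(C)C | intermediate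
12 | (1S)-1-{5-[(1S)-1-(tert-butyldimethylsilyloxy)ethyl]-2-(triisopropylsilyloxy)phenyl}buta-2,3-dien-1-ol | C=C=C[C@H](O)c1cc([C@H](C)O[Si](C)(C)C(C)(C)C)ccc1O[Si](C(C)C)(C(C)C)C(C)C | intermediate
13 | (1S)-1-{5-[(1S)-1-(tert-butyldimethylsilyloxy)ethyl]-2-hydroxyphenyl}buta-2,3-dien-1-ol | C=C=C[C@H](O)c1cc([C@H](C)O[Si](C)(C)C(C)(C)C)ccc1O | intermediate
14 | carbon monoxide | [C-]#[O+] | starting material
15 | (3aR,8bR)-7-[(1S)-1-(tert-butyldimethylsilyloxy)ethyl]-3-methylidene-3a,8b-dihydrofuro[3,2-b][1]benzofuran-2(3H)-one | C=C1[C@H]2Oc3ccc([C@H](C)O[Si](C)(C)C(C)(C)C)cc3[C@H]2OC1=O | intermediate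
16 | (2R,3R)-5-[(1S)-1-(tert-butyldimethylsilyloxy)ethyl]-2-(3-hydroxyprop-1-en-2-yl)-2,3-dihydro-1-benzofuran-3-ol | C=C(CO)[C@H]1Oc2ccc([C@H](C)O[Si](C)(C)C(C)(C)C)cc2[C@H]1O | intermediate
17 | (2R,3R)-2-[3-(tert-butyldimethylsilyloxy)prop-1-en-2-yl]-5-[(1S)-1-(tert-butyldimethylsilyloxy)ethyl]-2,3-dihydro-1-benzofuran-3-ol | C=C(CO[Si](C)(C)C(C)(C)C)[C@H]1Oc2ccc([C@H](C)O[Si](C)(C)C(C)(C)C)cc2[C@H]1O | intermediate
18 | (2R,3R)-2-[3-(tert-butyldimethylsilyloxy)prop-1-en-2-yl]-5-[(1S)-1-(tert-butyldimethylsilyloxy)ethyl]-2,3-dihydro-1-benzofuran-3-yl 3-methylbutanoate | C=C(CO[Si](C)(C)C(C)(C)C)[C@H]1Oc2ccc([C@H](C)O[Si](C)(C)C(C)(C)C)cc2[C@H]1OC(=O)CC(C)C | intermediate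
19 | (2R,3R)-5-[(1S)-1-hydroxyethyl]-2-(3-hydroxyprop-1-en-2-yl)-2,3-dihydro-1-benzofuran-3-yl 3-methylbutanoate | C=C(CO)[C@H]1Oc2ccc([C@H](C)O)cc2[C@H]1OC(=O)CC(C)C | intermediate
20 | (2R,3R)-5-[(1S)-1-hydroxyethyl]-2-(3-oxoprop-1-en-2-yl)-2,3-dihydro-1-benzofuran-3-yl 3-methylbutanoate | C=C(C=O)[C@H]1Oc2ccc([C@H](C)O)cc2[C@H]1OC(=O)CC(C)C | intermediate
21 | (2R,3R)-5-[(1S)-1-acetoxyethyl]-2-(3-oxoprop-1-en-2-yl)-2,3-dihydro-1-benzofuran-3-yl 3-methylbutanoate | C=C(C=O)[C@H]1Oc2ccc([C@H](C)OC(C)=O)cc2[C@H]1OC(=O)CC(C)C | target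

Total step count: 15
Longest linear sequence: 15 steps (1 to 21); 5, 9 and 14 enter as commercial one-step inputs.

Steps most likely to fail

Step 9. The carbinol oxygen may add to the allene terminus before the phenol adds, which would divert material to a 2,5-dihydrofuran or, after carbonylation and capture by the phenol, to an isomeric six-membered lactone; acid released during turnover may also ionise the ortho-hydroxybenzylic alcohol.

Step 6. Facial selectivity may be poor or addition slow with the hindered ortho-silyloxy aldehyde, and ethyl transfer from Et2Zn may compete. The fallback sets out from 8 and comes back at 12, using a stoichiometric chiral boron reagent in place of catalysis. The B-propargyl-1,3,2-diazaborolidine, made in the flask from allenyltributylstannane and the B-bromo-diazaborolidine of N,N′-bis(p-toluenesulfonyl)-1,2-diphenylethane-1,2-diamine (antipode chosen for Si-face attack), adds to 8 at −78 °C through a cyclic SE2′ transition state. This should give allenyl carbinol 12 directly, which also bypasses step 7; no new compound of the route arises (F0).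

Step 14. Chemoselectivity may be lost through over-oxidation of the electron-rich secondary benzylic alcohol to the aryl ketone. The fallback sets out from 19 and comes back at 21, and it distinguishes the two hydroxyls by protection instead of by the oxidant. The primary hydroxyl of 19 is silylated selectively (TESCl, imidazole, CH2Cl2, −40 °C) to the primary triethylsilyl ether F1. The side-chain alcohol is acetylated (Ac2O, pyridine, DMAP) to the acetate F2, and HF·pyridine releases the allylic alcohol F3. Dess–Martin periodinane buffered with NaHCO3 (or MnO2) then oxidises the only free hydroxyl to the enal 21.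

Further compounds
F0 | step 6 | none | none
F1 | step 14 | (2R,3R)-5-[(1S)-1-hydroxyethyl]-2-[3-(triethylsilyloxy)prop-1-en-2-yl]-2,3-dihydro-1-benzofuran-3-yl 3-methylbutanoate | C=C(CO[Si](CC)(CC)CC)[C@H]1Oc2ccc([C@H](C)O)cc2[C@H]1OC(=O)CC(C)C
F2 | step 14 | (2R,3R)-5-[(1S)-1-acetoxyethyl]-2-[3-(triethylsilyloxy)prop-1-en-2-yl]-2,3-dihydro-1-benzofuran-3-yl 3-methylbutanoate | C=C(CO[Si](CC)(CC)CC)[C@H]1Oc2ccc([C@H](C)OC(C)=O)cc2[C@H]1OC(=O)CC(C)C
F3 | step 14 | (2R,3R)-5-[(1S)-1-acetoxyethyl]-2-(3-hydroxyprop-1-en-2-yl)-2,3-dihydro-1-benzofuran-3-yl 3-methylbutanoate | C=C(CO)[C@H]1Oc2ccc([C@H](C)OC(C)=O)cc2[C@H]1OC(=O)CC(C)C
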